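## Structural features

The target 28 is a 2-hydroxychroman-4-one. A benzene ring A without any hydrogen (C4a, C5–OH, C6–OMe, C7–OH, C8–Me, C8a) is fused along C4a–C8a to a dihydropyranone ring C (O1, hemiacetal C2, C3, ketone C4), and C3 carries a hydroxy(4-hydroxyphenyl)methyl arm whose carbinol carbon is C9. The stereocentres C2 (S), C3 (R) and C9 (S) are contiguous, and the C2 hydroxyl and the C3 side chain are trans on ring C. C2 is a hemiacetal and C3 lies between the ketone and the masked aldehyde, so both can invert by ring–chain tautomerism and enolisation. C9 is configurationally stable but fragile: it is a β-hydroxy ketone carbinol on a para-hydroxybenzylic carbon, open to dehydration, retro-aldol cleavage and quinone methide formation. The lactol loses water to a chromone under acid, and its open formyl ketone form could re-close on O5 instead of O8a, which would swap methoxy and methyl relative to the ring oxygen. The real difficulty is a fully substituted ring whose four oxygens must each end in a different state, joined to an end game that tolerates neither acid, base nor forcing reduction. The key step uses the para relationship of O6 and O8a across the C7–C8 edge: C8a–C4a–C5–C6 with its three oxygens is the skeleton of a 2,3-dioxygenated furan whose ring oxygen becomes O8a, while C7 (as an acetyl-bearing carbon, latent O7) and C8 (with its methyl) are the two carbons of an alkynyl ketone.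

## Logic of the disconnections

**28 ⇒ 27 ⇒ 26.** The three O–benzyl bonds (O5, O7, O4') and the O–Si bond at C9 are cut. The target itself must only ever be formed under neutral conditions, and an ether on O5 until the last step makes closure of ring C on O8a the only possibility. The gain is a fully masked lactol. The demand is a hydrogenolysis that spares the benzylic C9–O bond and a buffered desilylation.

**26 ⇒ 24.** The C2–C3 bond and the O1–C2 bond are cut, which removes a one-carbon unit at the formate level. C2 sits on the enolisable C3 and its aldehyde closes by itself on the neighbouring phenol, so ring C and two stereolabile centres disappear together. The forward step must formylate the enolate of a β-silyloxy ketone faster than that enolate expels silyloxide, and must avoid dehydration on work-up.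

**24 ⇒ 22 ⇒ 15 + 21.** The C4–C4a bond is cut as an oxygen-to-carbon acyl shift, then the O8a–acyl ester bond. C4a is the one ring position without a substituent and lies ortho to O8a, so the acyl group can be delivered regiospecifically from that oxygen. The molecule falls into a ring A phenol and a side-chain acid that already holds C9. The demand is that the aryl–metal attacks the adjacent ester carbonyl faster than it removes the ester α-hydrogens.

**21 ⇒ 19 ⇒ 18 ⇒ 17 ⇒ 16.** The C9–H bond (the only reagent-controlled stereocentre) and the bond between the ketone α-carbon and the ester carbon are cut. An aryl β-keto ester is a reliable substrate for catalytic asymmetric reduction. The demand is high enantioselectivity and a silyl ether that survives strong bases yet leaves under buffered fluoride.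

**15 ⇒ 14 ⇒ 12 ⇒ 11 ⇒ 9 ⇒ 8 ⇒ 7.** These are functional group changes on ring A: the C7–O bond goes back to the C7–acetyl bond, O6–methyl to O6–silyl, C4a–Br to C4a–H, and O8a carries a temporary acetal cap. The order is forced. O6 is methylated while C7 still bears the ketone, so no acyl group can wander. O8a is capped while O6 and O7 are addressed. The bromine blocks the only free ring position during the peracid step and later triggers the acyl shift.

**7 ⇒ 4 + 5.** The C6–C7 and C8–C8a bonds are cut. This takes ring A back to a furan and an alkyne in one step and delivers O8a free, O6 silylated, O5 benzylated and C4a open. The demand is regiocontrol in the cycloaddition and clean opening of the oxygen bridge.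

**4 ⇒ 3 ⇒ 2 ⇒ 1.** The O–Si and O–benzyl bonds and the enol unsaturation are removed, leading to a commercial hydroxy lactone. The demand is O- rather than C-alkylation of a small acidic enol.

## Other disconnections considered

**Alternative 1:** The cut runs through C3–C4 and the bond from C2 to its hydroxyl oxygen. Ring A would arrive as the nitrile oxide A2 (2,4,6-tris(tert-butyldimethylsilyloxy)-3-methoxy-5-methylbenzonitrile oxide, its nitrile carbon being C4). C2, C3, C9 and the second arene would arrive as the enaminone A3 ((E)-1-[4-(tert-butyldimethylsilyloxy)phenyl]-3-(dimethylamino)prop-2-en-1-one). A 1,3-dipolar cycloaddition followed by loss of dimethylamine would give the 4-aroylisoxazole A1 ([4-(tert-butyldimethylsilyloxy)phenyl]{3-[2,4,6-tris(tert-butyldimethylsilyloxy)-3-methoxy-5-methylphenyl]isoxazol-4-yl}methanone).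
- In favour: the union is convergent, the regiochemistry of nitrile oxide–enaminone additions is dependable, a di-ortho-substituted nitrile oxide resists dimerisation, and the isoxazole hides the formyl ketone as a stable aromatic ring.
- Against: C9 enters as a ketone between two aromatic groups and would need a later enantioselective reduction. Unmasking needs N–O cleavage and enaminone hydrolysis, under which the lactol can dehydrate. O5 and O8a carry the same silyl group in A1, so nothing decides which closes ring C. The hexasubstituted ring A with a carbon on C4a must still be built.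
- Comparison: on structure it is weaker (C9 at the wrong oxidation level, O5 and O8a not told apart) but better at masking the formyl ketone. On mechanism it is the equal of the chosen key step, both being regiocontrolled cycloadditions of a polarised pair. On step economy it is the equal in convergence but gives no shortening, since ring A is not addressed and reduction, N–O cleavage and hydrolysis are added.

**Alternative 2:** The cut is the C4a–C8a bond of ring A, traced to the cyclobutenone A5 (4-(1-ethoxyethenyl)-4-methoxy-2-methyl-3-(propan-2-yloxy)cyclobut-2-en-1-one), in principle available from a dialkyl squarate. Heating would open it to a dienylketene, and 6π electrocyclisation would give the phenol A4 (5-ethoxy-4-methoxy-2-methyl-3-(propan-2-yloxy)phenol) with O8a free and C4a open.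
- In favour: O6 is already methylated and O7 already present, so neither a Baeyer–Villiger oxidation nor a silyl-to-methyl exchange is needed. Outward rotation of the 4-alkoxy group in the ring opening places the alkenyl group for closure. The substitution pattern follows from the order of additions to the squarate.
- Against: O5 and O7 emerge as ethyl and isopropyl ethers. Their cleavage needs boron or aluminium halides that the lactol and the benzylic carbinol would not survive, so they would have to be exchanged for benzyl groups early. The second organolithium addition to an unsymmetrical cyclobutenedione also needs regiocontrol.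
- Comparison: on structure A4 is the equal of 7 (free O8a, open C4a, every oxygen different) and better in oxidation pattern. On mechanism the thermal cascade is at least as dependable as the cycloaddition. On step economy it is better up to the ring A phenol, and that lead would be largely spent on the protecting-group exchange.

**Alternative 3:** The cut is the O1–C8a bond. Ring C would be closed from the 2-bromoaryl formyl ketone A7 ((3S)-2-[2-bromo-5-methoxy-4,6-bis(methoxymethoxy)-3-methylbenzoyl]-3-(tert-butyldimethylsilyloxy)-3-[4-(methoxymethoxy)phenyl]propanal) by intramolecular O-arylation of its enol under CuI catalysis. The product would be the chromone A6 (3-[(R)-(tert-butyldimethylsilyloxy)[4-(methoxymethoxy)phenyl]methyl]-6-methoxy-5,7-bis(methoxymethoxy)-8-methyl-4H-chromen-4-one; the descriptor changes with the ranking, the spatial arrangement at C9 is that of the target).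
- In favour: the halogen position alone decides which oxygen closes the ring, which is the equal of the benzyl block on O5 in the chosen plan. No free phenol is needed, so ring A can carry uniform protecting groups, which is better in protecting-group economy.
- Against: the closure gives a chromone, so C2–C3 would have to be hydrated against the stability of the pyrone, and C3 would be created there without control. Hot basic copper conditions meet a β-silyloxy 1,3-dicarbonyl compound prone to elimination. The methoxymethyl ethers need acid at the end, which favours the chromone and endangers C9. A7 still needs a formylation like step 17 and a hexasubstituted bromoarene.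
- Comparison: on structure it reaches the wrong oxidation pattern at C2/C3, whereas the chosen plan forms the hemiacetal directly. On mechanism the enol O-arylation is well founded and equal in regiocontrol. On step economy it saves the capping and release of O8a but adds the hydration problem, so no net gain is expected.

Key step: step 4

Assumption: C2 (hemiacetal) and C3 (between the ketone and the masked aldehyde) equilibrate, and the (2S,3R) arrangement is taken to be the most stable one for a 9S carbinol, so only C9 is set by a reagent.

## Route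

Step 1
Reactants: 1 α-hydroxy-γ-butyrolactone (racemic 3-hydroxyoxolan-2-one)
Product: 2 3-hydroxyfuran-2(5H)-one (enol form of dihydrofuran-2,3-dione)
Conditions: IBX, EtOAc, 80 °C; filtration, concentration
Reagents that add atoms: none
Why: Oxidation of a secondary α-hydroxy lactone to the α-keto lactone with a hypervalent iodine reagent; the keto lactone has β-hydrogens and should rest as the conjugated enol, and the non-aqueous work-up avoids losing the small acidic product to water.

Step 2
Reactants: 2 3-hydroxyfuran-2(5H)-one
Product: 3 3-(benzyloxy)furan-2(5H)-one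
Conditions: BnBr, K2CO3, DMF, 0 °C → rt
Reagents that add atoms: benzyl bromide, BrCc1ccccc1
Why: Williamson O-alkylation of an acidic enol of the diosphenol type, which should react at the hard oxygen and not at C4.

Step 3
Reactants: 3 3-(benzyloxy)furan-2(5H)-one
Product: 4 3-(benzyloxy)-2-(tert-butyldimethylsilyloxy)furan
Conditions: TBSOTf, Et3N, CH2Cl2, 0 °C; used crude
Reagents that add atoms: tert-butyldimethylsilyl trifluoromethanesulfonate, CC(C)(C)[Si](C)(C)OS(=O)(=O)C(F)(F)F
Why: Soft enolisation of a butenolide: silylation of the lactone carbonyl oxygen and loss of a C5 proton should give the aromatic 2-silyloxyfuran, the standard entry to this diene class.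

Step 4
Reactants: 4 3-(benzyloxy)-2-(tert-butyldimethylsilyloxy)furan; 5 3-pentyn-2-one
Product: 7 1-[3-(benzyloxy)-2-(tert-butyldimethylsilyloxy)-5-hydroxy-6-methylphenyl]ethan-1-one, via oxanorbornadiene 6 (not isolated)
Conditions: toluene, 90 °C, sealed tube; then silica gel, CH2Cl2, rt
Reagents that add atoms: none
Why: Diels–Alder cycloaddition of an electron-rich 2-silyloxyfuran with an acetylenic ketone followed by opening of the oxygen bridge, the known way from silyloxyfurans and activated alkynes to para-oxygenated phenols. Ring A closes in a [4+2] mode: furan C5 (future C8a) bonds to the methyl-bearing β-carbon of 5 (C8) and furan C2 (future C6) to the acyl-bearing carbon (C7), giving the bridged adduct 6. The bridge C–O bond at the silyloxy-bearing bridgehead should then ionise, because the cation is stabilised by the silyloxy oxygen, and loss of the hydrogen at the other bridgehead aromatises the ring; the former furan oxygen ends as the free O8a phenol and the silyl group stays on O6. No stereocentre survives, since both bridgehead carbons of 6 become aromatic. The selectivity needed is regiochemical: the unsubstituted furan C5 is the most nucleophilic terminus of the silyl dienolate and the ynone β-carbon the electrophilic one, so their bond forms first and places methyl next to the phenol carbon; the 3-benzyloxy group pushes density toward C2, but this carbon is the acetal-like terminus and should not override the match. The hydrogen on furan C5 is essential, as it is the one lost on aromatisation, and the product carries a different group on each oxygen with C4a still open.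

Step 5
Reactants: 7 1-[3-(benzyloxy)-2-(tert-butyldimethylsilyloxy)-5-hydroxy-6-methylphenyl]ethan-1-one
Product: 8 1-[3-(benzyloxy)-4-bromo-2-(tert-butyldimethylsilyloxy)-5-hydroxy-6-methylphenyl]ethan-1-one
Conditions: NBS, MeCN, −20 → 0 °C
Reagents that add atoms: N-bromosuccinimide, BrN1C(=O)CCC1=O
Why: Electrophilic aromatic bromination ortho to a free phenol; C4a is the only unsubstituted ring position and is activated by O8a and O5. The bromine blocks this electron-rich site during the peracid step and later triggers the acyl shift.

Step 6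
Reactants: 8 1-[3-(benzyloxy)-4-bromo-2-(tert-butyldimethylsilyloxy)-5-hydroxy-6-methylphenyl]ethan-1-one
Product: 9 1-[3-(benzyloxy)-4-bromo-2-(tert-butyldimethylsilyloxy)-5-(methoxymethoxy)-6-methylphenyl]ethan-1-one
Conditions: MOMCl, i-Pr2NEt, CH2Cl2, 0 → 40 °C
Reagents that add atoms: chloromethyl methyl ether, COCCl
Why: Protection of the phenol as a methoxymethyl acetal by O-alkylation; the cap keeps O8a out of the methylation of O6 and away from the peracid, and can later be removed without touching benzyl ethers.

Step 7
Reactants: 9 1-[3-(benzyloxy)-4-bromo-2-(tert-butyldimethylsilyloxy)-5-(methoxymethoxy)-6-methylphenyl]ethan-1-one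
Product: 11 1-[3-(benzyloxy)-4-bromo-2-methoxy-5-(methoxymethoxy)-6-methylphenyl]ethan-1-one, via cesium aryloxide 10 (not isolated)
Conditions: CsF, MeI, DMF, rt
Reagents that add atoms: iodomethane, CI
Why: Fluoride cleavage of the aryl silyl ether and Williamson methylation of the released aryloxide in one pot; it is done while C7 still bears the ketone, so no neighbouring acyloxy group can migrate to O6.

Step 8
Reactants: 11 1-[3-(benzyloxy)-4-bromo-2-methoxy-5-(methoxymethoxy)-6-methylphenyl]ethan-1-one
Product: 12 3-(benzyloxy)-4-bromo-2-methoxy-5-(methoxymethoxy)-6-methylphenyl acetate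
Conditions: mCPBA, CH2Cl2, 0 °C → rt
Reagents that add atoms: 3-chloroperoxybenzoic acid, OOC(=O)c1cccc(Cl)c1
Why: Baeyer–Villiger oxidation; the electron-rich ortho-methoxy aryl group should migrate in preference to methyl, and the di-ortho-substituted ketone is twisted out of conjugation and adds peracid readily. The fully substituted ring offers no site for electrophilic hydroxylation, and the acetal tolerates the weak carboxylic acid.

Step 9
Reactants: 12 3-(benzyloxy)-4-bromo-2-methoxy-5-(methoxymethoxy)-6-methylphenyl acetate
Product: 14 1,3-bis(benzyloxy)-4-bromo-2-methoxy-5-(methoxymethoxy)-6-methylbenzene, via phenol 13 (not isolated)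
Conditions: K2CO3, MeOH, rt; evaporation; then BnBr, DMF, 50 °C
Reagents that add atoms: benzyl bromide, BrCc1ccccc1
Why: Base-catalysed methanolysis of the aryl acetate and Williamson benzylation of the O7 aryloxide in the same flask; the acetate is replaced by an ether that withstands organolithium and amide bases and leaves with the other benzyl groups at the end.

Step 10
Reactants: 14 1,3-bis(benzyloxy)-4-bromo-2-methoxy-5-(methoxymethoxy)-6-methylbenzene
Product: 15 3,5-bis(benzyloxy)-2-bromo-4-methoxy-6-methylphenol
Conditions: HCl (aq. 3 M), MeOH/THF, 50 °C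
Reagents that add atoms: none
Why: Acid-catalysed methanolysis of the aryl methoxymethyl acetal; benzyl and methyl aryl ethers and the aryl bromide are inert here, so only O8a is released.

Step 11
Reactants: 16 4'-(benzyloxy)acetophenone (the commercial benzyl ether of 4'-hydroxyacetophenone)
Product: 17 methyl 3-[4-(benzyloxy)phenyl]-3-oxopropanoate
Conditions: NaH, (MeO)2CO, THF, reflux; AcOH work-up
Reagents that add atoms: dimethyl carbonate, COC(=O)OC
Why: Crossed Claisen condensation of the methyl ketone enolate with a non-enolisable carbonate, driven by formation of the stabilised β-keto ester enolate.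

Step 12
Reactants: 17 methyl 3-[4-(benzyloxy)phenyl]-3-oxopropanoate
Product: 18 methyl (S)-3-[4-(benzyloxy)phenyl]-3-hydroxypropanoate
Conditions: RuCl(p-cymene)[(S,S)-TsDPEN] (cat.), HCO2H/Et3N, 30 °C
Reagents that add atoms: none
Why: Noyori–Ikariya asymmetric transfer hydrogenation of an aryl ketone; the (S,S) catalyst should deliver hydride to the face that sets the aryl group against the η6-arene ligand, as with acetophenone. Because aryl outranks CH2CO2Me just as it outranks methyl, this is the S carbinol, which is C9 of the target; the benzyl ether is inert to the ruthenium hydride.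

Step 13
Reactants: 18 methyl (S)-3-[4-(benzyloxy)phenyl]-3-hydroxypropanoate
Product: 19 (S)-3-[4-(benzyloxy)phenyl]-3-hydroxypropanoic acid
Conditions: LiOH, THF/H2O, 0 °C → rt; then HCl (aq.) to pH 3
Reagents that add atoms: lithium hydroxide, [Li+].[OH-]
Why: Ester saponification, placed before silylation so that no silyl ether meets hydroxide; C9 has no acidic hydrogen and should keep its configuration.

Step 14
Reactants: 19 (S)-3-[4-(benzyloxy)phenyl]-3-hydroxypropanoic acid
Product: 21 (S)-3-[4-(benzyloxy)phenyl]-3-(triethylsilyloxy)propanoic acid, via silyl ester 20 (not isolated)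
Conditions: Et3SiCl (2.5 equiv), imidazole, DMF, 0 °C → rt; then H2O, 0 °C
Reagents that add atoms: chlorotriethylsilane, CC[Si](CC)(CC)Cl
Why: Silylation of hydroxyl and carboxyl groups followed by selective hydrolysis of the far more labile silyl ester; the triethylsilyl ether should survive carbodiimide coupling, organolithium and amide bases and still leave under buffered fluoride.

Step 15
Reactants: 15 3,5-bis(benzyloxy)-2-bromo-4-methoxy-6-methylphenol; 21 (S)-3-[4-(benzyloxy)phenyl]-3-(triethylsilyloxy)propanoic acid
Product: 22 3,5-bis(benzyloxy)-2-bromo-4-methoxy-6-methylphenyl (S)-3-[4-(benzyloxy)phenyl]-3-(triethylsilyloxy)propanoate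
Conditions: EDC·HCl, DMAP, CH2Cl2, 0 °C → rt
Reagents that add atoms: none
Why: Steglich-type carbodiimide esterification with nucleophilic catalysis, suited to a di-ortho-substituted phenol; the neutral conditions preserve the β-silyloxy group and C9.

Step 16
Reactants: 22 3,5-bis(benzyloxy)-2-bromo-4-methoxy-6-methylphenyl (S)-3-[4-(benzyloxy)phenyl]-3-(triethylsilyloxy)propanoate
Product: 24 (S)-1-[2,4-bis(benzyloxy)-6-hydroxy-3-methoxy-5-methylphenyl]-3-[4-(benzyloxy)phenyl]-3-(triethylsilyloxy)propan-1-one, via aryllithium 23 (not isolated)
Conditions: t-BuLi (2.1 equiv), THF/Et2O, −100 → −78 °C; AcOH quench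
Reagents that add atoms: none
Why: Anionic Fries rearrangement triggered by bromine–lithium exchange: the C4a aryllithium attacks the carbonyl of the adjacent O8a ester, so the acyl group moves from oxygen to carbon and forms the C4–C4a bond regiospecifically, releasing the O8a phenoxide. Exchange with t-BuLi at this temperature should outrun addition to the ester and α-deprotonation, and C9 is not involved.

Step 17
Reactants: 24 (S)-1-[2,4-bis(benzyloxy)-6-hydroxy-3-methoxy-5-methylphenyl]-3-[4-(benzyloxy)phenyl]-3-(triethylsilyloxy)propan-1-one
Product: 26 (2S,3R)-5,7-bis(benzyloxy)-3-[(S)-[4-(benzyloxy)phenyl](triethylsilyloxy)methyl]-2-hydroxy-6-methoxy-8-methylchroman-4-one, via formyl ketone 25 (not isolated)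
Conditions: LiN(i-Pr)2 (3 equiv), THF, −78 °C; HCO2CH2CF3, −78 → −50 °C; AcOH quench at −78 °C, then pH 7 buffer, rt
Reagents that add atoms: 2,2,2-trifluoroethyl formate, O=COCC(F)(F)F
Why: Crossed Claisen formylation of the ketone enolate with an activated formate ester, the reaction type that turns 2'-hydroxyaryl benzyl ketones into 2-hydroxyisoflavanones; on neutralisation 25 should close to the six-membered hemiacetal by 6-exo-trig addition of the O8a hydroxyl, the only closure possible while O5 is benzylated. C2 and C3 are stereolabile in 25 and in the lactol–aldehyde equilibrium and should settle 2,3-trans (axial anomeric hydroxyl anti to the C3 arm), with C3 dictated by the fixed C9 centre, which lets the aryl group lie beside the trigonal C4 and not beside C2. The low temperature and the lithium counter-ion are meant to keep the enolate from expelling the β-silyloxy group.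

Step 18
Reactants: 26 (2S,3R)-5,7-bis(benzyloxy)-3-[(S)-[4-(benzyloxy)phenyl](triethylsilyloxy)methyl]-2-hydroxy-6-methoxy-8-methylchroman-4-one
Product: 27 (2S,3R)-5,7-bis(benzyloxy)-3-[(S)-[4-(benzyloxy)phenyl](hydroxy)methyl]-2-hydroxy-6-methoxy-8-methylchroman-4-one
Conditions: HF·pyridine, pyridine, THF, 0 °C
Reagents that add atoms: none
Why: Fluoride cleavage of the triethylsilyl ether under pyridine buffering, mild enough for the hemiacetal; O5 is still benzylated, so any transient ring opening can only re-close on O8a.

Step 19
Reactants: 27 (2S,3R)-5,7-bis(benzyloxy)-3-[(S)-[4-(benzyloxy)phenyl](hydroxy)methyl]-2-hydroxy-6-methoxy-8-methylchroman-4-one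
Product: 28 (2S,3R)-2,5,7-trihydroxy-3-[(S)-hydroxy(4-hydroxyphenyl)methyl]-6-methoxy-8-methylchroman-4-one
Conditions: H2 (1 atm), Pd/C, EtOAc, rt
Reagents that add atoms: none
Why: Catalytic hydrogenolysis of three aryl benzyl ethers in a neutral aprotic medium, in which the hemiacetal should stay closed and no stereocentre is touched; the benzylic C9 hydroxyl is expected to persist because its hydrogenolysis needs acid assistance.

## Compound list

1 | α-hydroxy-γ-butyrolactone (racemic) | OC1CCOC1=O | starting material
2 | 3-hydroxyfuran-2(5H)-one | O=C1OCC=C1O | intermediate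
3 | 3-(benzyloxy)furan-2(5H)-one | O=C1OCC=C1OCc1ccccc1 | intermediate
4 | 3-(benzyloxy)-2-(tert-butyldimethylsilyloxy)furan | C(c1ccccc1)Oc1ccoc1O[Si](C)(C)C(C)(C)C | intermediate
5 | 3-pentyn-2-one | CC#CC(C)=O | starting material
6 | 1-[6-(benzyloxy)-1-(tert-butyldimethylsilyloxy)-3-methyl-7-oxabicyclo[2.2.1]hepta-2,5-dien-2-yl]ethan-1-one (racemic, not isolated) | CC(=O)C1=C(C)C2C=C(OCc3ccccc3)C1(O[Si](C)(C)C(C)(C)C)O2 | intermediate
7 | 1-[3-(benzyloxy)-2-(tert-butyldimethylsilyloxy)-5-hydroxy-6-methylphenyl]ethan-1-one | CC(=O)c1c(C)c(O)cc(OCc2ccccc2)c1O[Si](C)(C)C(C)(C)C | intermediate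
8 | 1-[3-(benzyloxy)-4-bromo-2-(tert-butyldimethylsilyloxy)-5-hydroxy-6-methylphenyl]ethan-1-one | CC(=O)c1c(C)c(O)c(Br)c(OCc2ccccc2)c1O[Si](C)(C)C(C)(C)C | intermediate
9 | 1-[3-(benzyloxy)-4-bromo-2-(tert-butyldimethylsilyloxy)-5-(methoxymethoxy)-6-methylphenyl]ethan-1-one | CC(=O)c1c(C)c(OCOC)c(Br)c(OCc2ccccc2)c1O[Si](C)(C)C(C)(C)C | intermediate
10 | cesium 6-acetyl-2-(benzyloxy)-3-bromo-4-(methoxymethoxy)-5-methylphenolate (not isolated) | CC(=O)c1c(C)c(OCOC)c(Br)c(OCc2ccccc2)c1[O-].[Cs+] | intermediate
11 | 1-[3-(benzyloxy)-4-bromo-2-methoxy-5-(methoxymethoxy)-6-methylphenyl]ethan-1-one | CC(=O)c1c(C)c(OCOC)c(Br)c(OCc2ccccc2)c1OC | intermediate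
12 | 3-(benzyloxy)-4-bromo-2-methoxy-5-(methoxymethoxy)-6-methylphenyl acetate | CC(=O)Oc1c(C)c(OCOC)c(Br)c(OCc2ccccc2)c1OC | intermediate
13 | 3-(benzyloxy)-4-bromo-2-methoxy-5-(methoxymethoxy)-6-methylphenol (not isolated) | Oc1c(C)c(OCOC)c(Br)c(OCc2ccccc2)c1OC | intermediate
14 | 1,3-bis(benzyloxy)-4-bromo-2-methoxy-5-(methoxymethoxy)-6-methylbenzene | COCOc1c(C)c(OCc2ccccc2)c(OC)c(OCc2ccccc2)c1Br | intermediate
15 | 3,5-bis(benzyloxy)-2-bromo-4-methoxy-6-methylphenol | COc1c(OCc2ccccc2)c(C)c(O)c(Br)c1OCc1ccccc1 | intermediate
16 | 4'-(benzyloxy)acetophenone | CC(=O)c1ccc(OCc2ccccc2)cc1 | starting material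
17 | methyl 3-[4-(benzyloxy)phenyl]-3-oxopropanoate | COC(=O)CC(=O)c1ccc(OCc2ccccc2)cc1 | intermediate
18 | methyl (S)-3-[4-(benzyloxy)phenyl]-3-hydroxypropanoate | COC(=O)C[C@H](O)c1ccc(OCc2ccccc2)cc1 | intermediate
19 | (S)-3-[4-(benzyloxy)phenyl]-3-hydroxypropanoic acid | OC(=O)C[C@H](O)c1ccc(OCc2ccccc2)cc1 | intermediate
20 | triethylsilyl (S)-3-[4-(benzyloxy)phenyl]-3-(triethylsilyloxy)propanoate (not isolated) | CC[Si](CC)(CC)OC(=O)C[C@H](O[Si](CC)(CC)CC)c1ccc(OCc2ccccc2)cc1 | intermediate
21 | (S)-3-[4-(benzyloxy)phenyl]-3-(triethylsilyloxy)propanoic acid | OC(=O)C[C@H](O[Si](CC)(CC)CC)c1ccc(OCc2ccccc2)cc1 | intermediate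
22 | 3,5-bis(benzyloxy)-2-bromo-4-methoxy-6-methylphenyl (S)-3-[4-(benzyloxy)phenyl]-3-(triethylsilyloxy)propanoate | COc1c(OCc2ccccc2)c(C)c(OC(=O)C[C@H](O[Si](CC)(CC)CC)c2ccc(OCc3ccccc3)cc2)c(Br)c1OCc1ccccc1 | intermediate
23 | 3,5-bis(benzyloxy)-2-lithio-4-methoxy-6-methylphenyl (S)-3-[4-(benzyloxy)phenyl]-3-(triethylsilyloxy)propanoate (not isolated) | COc1c(OCc2ccccc2)c(C)c(OC(=O)C[C@H](O[Si](CC)(CC)CC)c2ccc(OCc3ccccc3)cc2)c([Li])c1OCc1ccccc1 | intermediate
24 | (S)-1-[2,4-bis(benzyloxy)-6-hydroxy-3-methoxy-5-methylphenyl]-3-[4-(benzyloxy)phenyl]-3-(triethylsilyloxy)propan-1-one | COc1c(OCc2ccccc2)c(C)c(O)c(c1OCc1ccccc1)C(=O)C[C@H](O[Si](CC)(CC)CC)c1ccc(OCc2ccccc2)cc1 | intermediate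
25 | (3S)-2-[2,4-bis(benzyloxy)-6-hydroxy-3-methoxy-5-methylbenzoyl]-3-[4-(benzyloxy)phenyl]-3-(triethylsilyloxy)propanal (C2 not fixed, present as enol or lithium enolate, not isolated) | COc1c(OCc2ccccc2)c(C)c(O)c(c1OCc1ccccc1)C(=O)C(C=O)[C@H](O[Si](CC)(CC)CC)c1ccc(OCc2ccccc2)cc1 | intermediate
26 | (2S,3R)-5,7-bis(benzyloxy)-3-[(S)-[4-(benzyloxy)phenyl](triethylsilyloxy)methyl]-2-hydroxy-6-methoxy-8-methylchroman-4-one | COc1c(OCc3ccccc3)c(C)c2c(c1OCc1ccccc1)C(=O)[C@H]([C@H](O[Si](CC)(CC)CC)c1ccc(OCc3ccccc3)cc1)[C@@H](O)O2 | intermediate
27 | (2S,3R)-5,7-bis(benzyloxy)-3-[(S)-[4-(benzyloxy)phenyl](hydroxy)methyl]-2-hydroxy-6-methoxy-8-methylchroman-4-one | COc1c(OCc3ccccc3)c(C)c2c(c1OCc1ccccc1)C(=O)[C@H]([C@H](O)c1ccc(OCc3ccccc3)cc1)[C@@H](O)O2 | intermediate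
28 | (2S,3R)-2,5,7-trihydroxy-3-[(S)-hydroxy(4-hydroxyphenyl)methyl]-6-methoxy-8-methylchroman-4-one | COc1c(O)c(C)c2c(c1O)C(=O)[C@H]([C@H](O)c1ccc(O)cc1)[C@@H](O)O2 | target

## Step count and least certain steps

Total: 19 steps. Longest linear sequence: 15 steps (steps 1–10, then 15–19); the side-chain branch (steps 11–14) joins at step 15.

**Step 4 (key step).** The most likely failure is a slow cycloaddition at the methyl-substituted alkyne terminus. Desilylation of 4, or conjugate addition without ring closure, could then compete, and the opposing 3-benzyloxy donor could erode the regiochemistry. The fallback sets out from 4 and uses but-2-ynal, a smaller and more strongly polarised dienophile, in the same cycloaddition–aromatisation. This should give 3-(benzyloxy)-2-(tert-butyldimethylsilyloxy)-5-hydroxy-6-methylbenzaldehyde F1. Addition of MeMgBr (excess, Et2O, −78 °C, the first equivalent being taken up by the phenol) should give 1-[3-(benzyloxy)-2-(tert-butyldimethylsilyloxy)-5-hydroxy-6-methylphenyl]ethan-1-ol F2. Oxidation of this benzylic alcohol with MnO2 comes back to the route at 7.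

**Step 16.** The most likely failure is proton transfer from the ester α-methylene to the aryllithium, or attack of the alkyllithium on the aryl ester, followed by loss of the silyloxy group from the resulting enolate. The α-hydrogens are acidic and lie close to the carbanion. The fallback replaces the acyl shift by an intermolecular union; it sets out from 14, with the side chain taken from 18, and comes back at 24.
- Silylation of 18 (Et3SiCl, imidazole) should give methyl (S)-3-[4-(benzyloxy)phenyl]-3-(triethylsilyloxy)propanoate F3.
- Reduction with i-Bu2AlH at −78 °C should give (S)-3-[4-(benzyloxy)phenyl]-3-(triethylsilyloxy)propanal F4.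
- Bromine–lithium exchange on 14 (n-BuLi, THF, −78 °C) and addition to F4 should give (3S)-1-[2,4-bis(benzyloxy)-3-methoxy-6-(methoxymethoxy)-5-methylphenyl]-3-[4-(benzyloxy)phenyl]-3-(triethylsilyloxy)propan-1-ol F5 as a pair of carbinol epimers.
- Oxidation with DMP should give (S)-1-[2,4-bis(benzyloxy)-3-methoxy-6-(methoxymethoxy)-5-methylphenyl]-3-[4-(benzyloxy)phenyl]-3-(triethylsilyloxy)propan-1-one F6.
- Non-protic removal of the methoxymethyl group (Me3SiOTf, 2,2'-bipyridyl, CH2Cl2, 0 °C; then H2O) returns to 24.

**Step 17.** The most likely failure is β-elimination of the silyloxy group from the ketone enolate before C-formylation, with dehydration of the lactol on work-up as a second risk. The leaving group is benzylic and the elimination product is conjugated. An unfavourable epimer distribution at C3 is also possible; the minor epimer would then be separated at 26 and re-equilibrated with a trace of Et3N. The fallback avoids the lithium enolate; it sets out from 24 and comes back at 26.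
- Soft enolisation (Me3SiOTf, Et3N, CH2Cl2, 0 °C) should give the bis-silylated Z enol ether trimethyl{[(1Z,3S)-1-[2,4-bis(benzyloxy)-3-methoxy-5-methyl-6-(trimethylsilyloxy)phenyl]-3-[4-(benzyloxy)phenyl]-3-(triethylsilyloxy)prop-1-en-1-yl]oxy}silane F7.
- Mukaiyama aldol hydroxymethylation with aqueous formaldehyde and Yb(OTf)3 (cat.) in THF/H2O should give (3S)-1-[2,4-bis(benzyloxy)-6-hydroxy-3-methoxy-5-methylphenyl]-3-[4-(benzyloxy)phenyl]-2-(hydroxymethyl)-3-(triethylsilyloxy)propan-1-one F8.
- Oxidation of the primary alcohol with DMP/NaHCO3 should give the aldehyde, which closes to 26.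

**Step 19.** The most likely failure is over-reduction: hydrogenolysis of the benzylic C9–O bond once the para oxygen is free and the carbinol has become a para-hydroxybenzyl alcohol. The fallback changes the order of the end game and sets out from 26. Hydrogenolysis (H2, Pd/C, EtOAc) with the C9 oxygen still silylated should give (2S,3R)-2,5,7-trihydroxy-3-[(S)-(4-hydroxyphenyl)(triethylsilyloxy)methyl]-6-methoxy-8-methylchroman-4-one F9. Desilylation with Et3N·3HF in THF/MeCN then comes back at 28.

**Step 1.** The most likely failure is loss of material through self-condensation of the enolised keto lactone, or C-alkylation in step 2, because 2 is a small, acidic, aldol-prone enol. The fallback never forms the free enol; it sets out from 1 and comes back at 3.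
- O-Benzylation with benzyl 2,2,2-trichloroacetimidate and TfOH (cat.) should give 3-(benzyloxy)dihydrofuran-2(3H)-one F10.
- Enolate selenation (LiN(SiMe3)2, PhSeBr, THF, −78 °C) should give 3-(benzyloxy)-3-(phenylselanyl)dihydrofuran-2(3H)-one F11.
- Oxidation with H2O2 and selenoxide syn-elimination toward C4, the only β-hydrogens, returns to 3.

## Further compounds

F1 | step 4 | 3-(benzyloxy)-2-(tert-butyldimethylsilyloxy)-5-hydroxy-6-methylbenzaldehyde | O=Cc1c(C)c(O)cc(OCc2ccccc2)c1O[Si](C)(C)C(C)(C)C
F2 | step 4 | 1-[3-(benzyloxy)-2-(tert-butyldimethylsilyloxy)-5-hydroxy-6-methylphenyl]ethan-1-ol (racemic) | CC(O)c1c(C)c(O)cc(OCc2ccccc2)c1O[Si](C)(C)C(C)(C)C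
F3 | step 16 | methyl (S)-3-[4-(benzyloxy)phenyl]-3-(triethylsilyloxy)propanoate | COC(=O)C[C@H](O[Si](CC)(CC)CC)c1ccc(OCc2ccccc2)cc1
F4 | step 16 | (S)-3-[4-(benzyloxy)phenyl]-3-(triethylsilyloxy)propanal | O=CC[C@H](O[Si](CC)(CC)CC)c1ccc(OCc2ccccc2)cc1
F5 | step 16 | (3S)-1-[2,4-bis(benzyloxy)-3-methoxy-6-(methoxymethoxy)-5-methylphenyl]-3-[4-(benzyloxy)phenyl]-3-(triethylsilyloxy)propan-1-ol (both C1 epimers) | COCOc1c(C)c(OCc2ccccc2)c(OC)c(OCc2ccccc2)c1C(O)C[C@H](O[Si](CC)(CC)CC)c1ccc(OCc2ccccc2)cc1
F6 | step 16 | (S)-1-[2,4-bis(benzyloxy)-3-methoxy-6-(methoxymethoxy)-5-methylphenyl]-3-[4-(benzyloxy)phenyl]-3-(triethylsilyloxy)propan-1-one | COCOc1c(C)c(OCc2ccccc2)c(OC)c(OCc2ccccc2)c1C(=O)C[C@H](O[Si](CC)(CC)CC)c1ccc(OCc2ccccc2)cc1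
F7 | step 17 | trimethyl{[(1Z,3S)-1-[2,4-bis(benzyloxy)-3-methoxy-5-methyl-6-(trimethylsilyloxy)phenyl]-3-[4-(benzyloxy)phenyl]-3-(triethylsilyloxy)prop-1-en-1-yl]oxy}silane | COc1c(OCc2ccccc2)c(C)c(O[Si](C)(C)C)c(c1OCc1ccccc1)/C(O[Si](C)(C)C)=C/[C@H](O[Si](CC)(CC)CC)c1ccc(OCc2ccccc2)cc1
F8 | step 17 | (3S)-1-[2,4-bis(benzyloxy)-6-hydroxy-3-methoxy-5-methylphenyl]-3-[4-(benzyloxy)phenyl]-2-(hydroxymethyl)-3-(triethylsilyloxy)propan-1-one (both C2 epimers) | COc1c(OCc2ccccc2)c(C)c(O)c(c1OCc1ccccc1)C(=O)C(CO)[C@H](O[Si](CC)(CC)CC)c1ccc(OCc2ccccc2)cc1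
F9 | step 19 | (2S,3R)-2,5,7-trihydroxy-3-[(S)-(4-hydroxyphenyl)(triethylsilyloxy)methyl]-6-methoxy-8-methylchroman-4-one | COc1c(O)c(C)c2c(c1O)C(=O)[C@H]([C@H](O[Si](CC)(CC)CC)c1ccc(O)cc1)[C@@H](O)O2
F10 | step 1 | 3-(benzyloxy)dihydrofuran-2(3H)-one (racemic) | O=C1OCCC1OCc1ccccc1
F11 | step 1 | 3-(benzyloxy)-3-(phenylselanyl)dihydrofuran-2(3H)-one (racemic) | O=C1OCCC1(OCc1ccccc1)[Se]c1ccccc1
A1 | alternative 1 | [4-(tert-butyldimethylsilyloxy)phenyl]{3-[2,4,6-tris(tert-butyldimethylsilyloxy)-3-methoxy-5-methylphenyl]isoxazol-4-yl}methanone | O=C(c1ccc(O[Si](C)(C)C(C)(C)C)cc1)c1conc1-c1c(O[Si](C)(C)C(C)(C)C)c(OC)c(O[Si](C)(C)C(C)(C)C)c(C)c1O[Si](C)(C)C(C)(C)C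
A2 | alternative 1 | 2,4,6-tris(tert-butyldimethylsilyloxy)-3-methoxy-5-methylbenzonitrile oxide | [O-][N+]#Cc1c(O[Si](C)(C)C(C)(C)C)c(OC)c(O[Si](C)(C)C(C)(C)C)c(C)c1O[Si](C)(C)C(C)(C)C
A3 | alternative 1 | (E)-1-[4-(tert-butyldimethylsilyloxy)phenyl]-3-(dimethylamino)prop-2-en-1-one | CN(C)/C=C/C(=O)c1ccc(O[Si](C)(C)C(C)(C)C)cc1
A4 | alternative 2 | 5-ethoxy-4-methoxy-2-methyl-3-(propan-2-yloxy)phenol | COc1c(OC(C)C)c(C)c(O)cc1OCC
A5 | alternative 2 | 4-(1-ethoxyethenyl)-4-methoxy-2-methyl-3-(propan-2-yloxy)cyclobut-2-en-1-one (racemic) | CCOC(=C)C1(OC)C(OC(C)C)=C(C)C1=O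
A6 | alternative 3 | 3-[(R)-(tert-butyldimethylsilyloxy)[4-(methoxymethoxy)phenyl]methyl]-6-methoxy-5,7-bis(methoxymethoxy)-8-methyl-4H-chromen-4-one | COc1c(OCOC)c(C)c2occ([C@H](O[Si](C)(C)C(C)(C)C)c3ccc(OCOC)cc3)c(=O)c2c1OCOC
A7 | alternative 3 | (3S)-2-[2-bromo-5-methoxy-4,6-bis(methoxymethoxy)-3-methylbenzoyl]-3-(tert-butyldimethylsilyloxy)-3-[4-(methoxymethoxy)phenyl]propanal (C2 not fixed) | COc1c(OCOC)c(C)c(Br)c(c1OCOC)C(=O)C(C=O)[C@H](O[Si](C)(C)C(C)(C)C)c1ccc(OCOC)cc1
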